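Readings and results are simulated for substances that don't exist; scatter was added.

The reading at 4.0 d comes 2.33 d after the feed ends in ash, and the reckoning runs on that warm window, w.

| flask | starting material | partner | second substrate | third substrate | temperature | remark | time |
|---|---|---|---|---|---|---|---|
| Tuesday's | 0.10 M | 0.10 M | 0.10 M | 0.20 M | 20 °C | run made earlier |  |
| Saturday's | 0.10 M | 0.050 M | 0.10 M | 0.20 M | 35 °C | run made earlier |  |
| Friday's | 0.10 M | 0.20 M | 0.10 M | 0.20 M | 20 °C | run made earlier |  |
| Thursday's | 0.10 M | 0.10 M | 0.10 M | 0.30 M | 35 °C | run made earlier |  |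
| maple | 0.10 M | 0.100 M | 0.100 M | 0.200 M | 35 °C | everything together at the start | 4.0 d |
| oak | 0.10 M | 0.100 M | 0.100 M | 0.200 M (fed, over 40 h) | 35 °C | all else is in the flask from the start; the feed brings no volume worth counting | 4.0 d |
| ash | 0.10 M (fed, over 40 h) | 0.100 M | 0.100 M | 0.200 M |  | the addition at 5 °C, then warmed to 35 °C; the feed brings no volume worth counting | 4.0 d |
| elm | 0.10 M (fed, over 40 h) | 0.100 M | 0.100 M | 0.200 M | 35 °C | all else is in the flask from the start; the feed brings no volume worth counting | 4.0 d |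

| run | time / d | target / % | over-reaction product / % | starting material / % |
|---|---|---|---|---|
| Tuesday's | 0.417 | 31.5 | 0.4 | 64.8 |
| Tuesday's | 1.25 | 19.0 | 0.9 | 81.6 |
| Tuesday's | 2.00 | 9.8 | 0.1 | 89.0 |
| Tuesday's | 4.00 | 5.9 | 0 | 96.7 |
| Tuesday's | 5.00 | 1.2 | 0 | 98.5 |
| Tuesday's | 6.00 | 0 | 1.7 | 98.5 |
| Tuesday's | 8.00 | 0.3 | 0 | 98.4 |
| Saturday's | 0.208 | 7.4 | 0 | 93.8 |
| Saturday's | 0.333 | 5.0 | 0.6 | 96.2 |
| Saturday's | 0.417 | 3.9 | 0 | 97.4 |
| Saturday's | 0.625 | 0.3 | 0.8 | 97.5 |
| Saturday's | 1.04 | 0 | 0 | 100.6 |
| Saturday's | 1.67 | 1.9 | 0 | 101.9 |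
| Saturday's | 2.50 | 0.6 | 0 | 99.3 |
| Friday's | 0.417 | 60.1 | 0 | 39.0 |
| Friday's | 0.625 | 57.7 | 0 | 43.8 |
| Friday's | 0.833 | 50.9 | 0.3 | 48.8 |
| Friday's | 1.25 | 44.3 | 0 | 54.0 |
| Friday's | 2.00 | 36.9 | 0 | 62.1 |
| Friday's | 4.00 | 24.3 | 0 | 74.0 |
| Friday's | 5.00 | 21.2 | 0 | 78.0 |
| Thursday's | 0.208 | 16.3 | 0 | 86.0 |
| Thursday's | 0.625 | 1.1 | 1.3 | 97.9 |
| Thursday's | 1.04 | 0 | 0 | 100.0 |
| Thursday's | 1.67 | 0 | 0 | 101.1 |
| Thursday's | 2.50 | 0.6 | 0 | 100.9 |

(standard deviation of a reading: 1 percentage point)

- which flask leads in share of target in target plus over-reaction product ("all alike" within 1.5 percentage points) (maple / oak / ash / elm / all alike)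
- share of target in target plus over-reaction product at the end, maple
- share of target in target plus over-reaction product at the end, oak
- share of target in target plus over-reaction product at the end, ash
- share of target in target plus over-reaction product at the end, elm

- steps under discussion: starting material + partner <-> target; second substrate + partner -> second product; third substrate + partner -> third product; target -> over-reaction product; partner -> decomposed reagent

At 35 °C, in Saturday's run, target falls from 7.4% to 3.9% between 0.208 d and 0.417 d. That reads as 3.06 d⁻¹, the fall-off constant λ, a pseudo-first-order rate of loss of target. Over-reaction product gathers k, its own first-order constant, times the area under the target curve. A falling exponential of height H has area H/λ, so at the reading the odds, target over over-reaction product, are (λ/k)e^(−λw), and H cancels.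

With k near nil the share in ash approaches 100%, the bound from above, since the readings give k no floor. The bound from below needs a ceiling on k. Friday's last over-reaction reading, 0% at 5.00 d, places no value on k, but two standard deviations above it stand at 2 percentage points, and the curve's mean, taken from first and last readings, is 40.6%. So a rough ceiling for k at 20 °C is 0.00984 d⁻¹. Tuesday's target fell at 0.738 d⁻¹, and borrowing that 4.15-fold warming for k gives 0.0409 d⁻¹. The odds in ash are then 0.0588, a share of 5.55%. The bracket for ash runs from there to 100%. Maple's fall can begin 40 h sooner, which cuts its odds by a factor of 164, so this reckoning puts ash ahead of maple.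

The forecast names ash, with 2% for maple, 6% for oak, 40% for ash, inside the bracket, and 6% for elm: “Ash preserves partner longest”.

The flasks give 0.403% for maple, 6.70% for oak, 64.2% for ash and 0.173% for elm, so ash leads, its share inside the bracket.

    starting material + partner ⇌ target (K = 26.0 L mol⁻¹, k = 0.00487 L mol⁻¹ s⁻¹, Ea = 58.0 kJ mol⁻¹, ΔH = −28.0 kJ mol⁻¹)
    second substrate + partner → second product (k = 0.00298 L mol⁻¹ s⁻¹, Ea = 54.0 kJ mol⁻¹)
    third substrate + partner → third product (k = 3.03 × 10⁻⁴ L mol⁻¹ s⁻¹, Ea = 84.0 kJ mol⁻¹)
    target → over-reaction product (k = 3.27 × 10⁻⁸ s⁻¹, Ea = 107 kJ mol⁻¹)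
    partner → decomposed reagent (k = 1.06 × 10⁻⁵ s⁻¹, Ea = 94.0 kJ mol⁻¹)
    (constants at 35 °C)

In elm the step to second product had half its turnover behind it by 0.565 h and the step to decomposed reagent by 0.950 h, while the feed ran on. The neighbouring flask, elm left until 40 h and read then, held partner at 0% and second substrate at 28.5%, with a share of 68.6%. Those odds, cut by e^(−λw) with λ at 3.06 d⁻¹, give a share of 0.171% for elm at 4.0 d, where the flask stands at 0.173%.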